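**Plan**

- Enabling feature: ring B is a benzene with oxygen on C3 and C5, the acyl carbon on C4 between them and the CH2 link on C1 para to C4. This is the pattern formed when a vinylketene from a 3-substituted cyclobutenone combines with a 1-siloxyalkyne.
- Retrosynthesis: cut the aryl O–Si bond, return both ketones to lower oxidation levels (chain C=O to CH2, anisyl C=O to a silylated carbinol), then cut ring B at C3–C4, C5–C6 and C2–C3.
- The cyclobutenone is cut into dichloroketene and a terminal alkyne made from 4-methoxybenzaldehyde and propargyl bromide. The siloxyalkyne is cut into ethyl 5-methylhexanoate and one carbon from CH2Br2.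
- Forward: ring A is bought, the four-membered ring is made in steps 3–4, the chain arrives with the alkyne, ring B closes in step 6, one quinone oxidation sets both ketones, and fluoride frees the second phenol.
- Stereochemistry: the target has no stereocentre. The carbinol carbon made in step 1 is racemic and is erased in step 7.

Key step: step 6

Assumption: all intermediates with a carbinol carbon are carried as racemates (or diastereomer mixtures), since that centre becomes a ketone. TBS = tert-butyldimethylsilyl, TIPS = triisopropylsilyl.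

**Step 1**
Reactants: 1 4-methoxybenzaldehyde; 2 3-bromoprop-1-yne (propargyl bromide)
Product: 4 1-(4-methoxyphenyl)but-3-yn-1-ol (racemic), via allenylzinc bromide 3 (not isolated)
Conditions: Zn dust, THF, 0 °C to rt; aq NH4Cl
Reagents that add atoms: none
Why: Barbier propargylation, in which zinc inserts into the C–Br bond and allenylzinc bromide 3 adds to the aldehyde through its γ-carbon (SE2') to give the homopropargylic alcohol; the new carbinol centre forms as a racemate and is removed later by oxidation.

**Step 2**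
Reactants: 4 1-(4-methoxyphenyl)but-3-yn-1-ol
Product: 5 tert-butyl{[1-(4-methoxyphenyl)but-3-yn-1-yl]oxy}dimethylsilane
Conditions: TBSCl, imidazole, DMF, rt
Reagents that add atoms: tert-butyldimethylsilyl chloride, CC(C)(C)[Si](C)(C)Cl
Why: Standard silylation of a secondary alcohol; the silyl ether keeps the hydroxyl from being acylated in step 3 and later serves as the latent anisyl ketone.

**Step 3**
Reactants: 5 tert-butyl{[1-(4-methoxyphenyl)but-3-yn-1-yl]oxy}dimethylsilane; 6 trichloroacetyl chloride
Product: 8 3-{2-[tert-butyl(dimethyl)silyl]oxy-2-(4-methoxyphenyl)ethyl}-4,4-dichlorocyclobut-2-en-1-one, via dichloroketene 7 (not isolated)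
Conditions: Zn–Cu couple, Et2O/DME, rt, slow addition of 6
Reagents that add atoms: none
Why: Zinc dechlorination of 6 generates dichloroketene 7, which undergoes the known ketene–alkyne [2+2] cycloaddition in which the unsubstituted alkyne carbon bonds to the ketene carbonyl carbon, so the side chain ends on C3 of the cyclobutenone; DME ties up ZnCl2 and protects the benzylic silyl ether.

**Step 4**
Reactants: 8 3-{2-[tert-butyl(dimethyl)silyl]oxy-2-(4-methoxyphenyl)ethyl}-4,4-dichlorocyclobut-2-en-1-one
Product: 9 3-{2-[tert-butyl(dimethyl)silyl]oxy-2-(4-methoxyphenyl)ethyl}cyclobut-2-en-1-one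
Conditions: Zn dust, AcOH, TMEDA, EtOH, 0 °C to rt
Reagents that add atoms: none
Why: Reductive dehalogenation of the α,α-dichloroketone by zinc through zinc enolates; the amine buffer suppresses acid-promoted isomerisation or opening of the strained enone and spares the silyl ether.

**Step 5**
Reactants: 10 ethyl 5-methylhexanoate; 11 dibromomethane
Product: 14 triisopropyl[(6-methylhept-1-yn-1-yl)oxy]silane, via dibromomethyllithium 12 (not isolated), via lithium ynolate 13 (not isolated)
Conditions: lithium 2,2,6,6-tetramethylpiperidide, THF, −78 °C; LiN(SiMe3)2 then n-BuLi, −78 °C to rt; TIPSOTf, −78 to 0 °C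
Reagents that add atoms: triisopropylsilyl trifluoromethanesulfonate, CC(C)[Si](OS(=O)(=O)C(F)(F)F)(C(C)C)C(C)C
Why: Kowalski ynolate homologation, in which 12 adds to the ester, the dibromo ketone enolate undergoes bromine–lithium exchange and the carbenoid rearranges with 1,2-shift of the alkyl group to ynolate 13, which the hard silyl triflate traps on oxygen.

**Step 6**
Reactants: 9 3-{2-[tert-butyl(dimethyl)silyl]oxy-2-(4-methoxyphenyl)ethyl}cyclobut-2-en-1-one; 14 triisopropyl[(6-methylhept-1-yn-1-yl)oxy]silane
Product: 19 5-{2-[tert-butyl(dimethyl)silyl]oxy-2-(4-methoxyphenyl)ethyl}-2-(4-methylpentyl)-3-(triisopropylsilyloxy)phenol, via vinylketene 15 (not isolated), via vinylcyclobutenone 16 (not isolated), via dienylketene 17 (not isolated), via cyclohexadienone 18 (not isolated)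
Conditions: toluene, 80 °C, argon, 14 in slight excess
Reagents that add atoms: none
Why: At 80 °C cyclobutenone 9 should open reversibly (4π electrocyclic) to vinylketene 15, whose ketene C=C is captured in a [2+2] cycloaddition by the electron-rich alkyne 14 to give 4-vinylcyclobutenone 16. A second 4π opening gives dienylketene 17, and ring B closes by a thermal 6π electrocyclisation that joins the ketene carbon to the terminal methylene, after which dienone 18 tautomerises to the phenol; in the numbering of 19 the C1–C2, C3–C4 and C1–C6 bonds are new. The closest known reaction is the Danheiser benzannulation of 3-alkylcyclobutenones with triisopropylsilyl ynol ethers, which gives resorcinol monosilyl ethers of this substitution pattern. No stereocentre is created, and the racemic carbinol carbon is a spectator. The step needs regiocontrol in the ketene–alkyne [2+2]: oxygen donation makes the alkyl-bearing alkyne carbon the nucleophilic end, so it bonds to the electrophilic ketene carbonyl carbon and the 4-methylpentyl group ends between hydroxyl and silyloxy, while the C3 substituent of the cyclobutenone is forced para to it. The silyl ethers and the anisole are inert under these neutral thermal conditions.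

**Step 7**
Reactants: 19 5-{2-[tert-butyl(dimethyl)silyl]oxy-2-(4-methoxyphenyl)ethyl}-2-(4-methylpentyl)-3-(triisopropylsilyloxy)phenol
Product: 23 1-{2-hydroxy-4-[2-(4-methoxyphenyl)-2-oxoethyl]-6-(triisopropylsilyloxy)phenyl}-4-methylpentan-1-one, via quinone methide 20 (not isolated), via benzylic alcohol 21 (not isolated), via chain ketone 22 (not isolated)
Conditions: DDQ (3.5 equiv), 1,4-dioxane/H2O, 0 °C to rt
Reagents that add atoms: water, O
Why: Quinone dehydrogenation should act only at the two benzylic carbons whose cations an oxygen lone pair can stabilise: the phenol loses hydride from the ortho chain CH2 to give quinone methide 20, which takes up water to 21 and is dehydrogenated again to the hydrogen-bonded ortho-hydroxyaryl ketone 22, while the 4-methoxybenzylic silyl ether loses hydride to a silyloxocarbenium ion that water desilylates to the aryl ketone; the CH2 link is meta to both ring B oxygens and should be left alone.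

**Step 8**
Reactants: 23 1-{2-hydroxy-4-[2-(4-methoxyphenyl)-2-oxoethyl]-6-(triisopropylsilyloxy)phenyl}-4-methylpentan-1-one
Product: 24 1-{2,6-dihydroxy-4-[2-(4-methoxyphenyl)-2-oxoethyl]phenyl}-4-methylpentan-1-one (CNP0142242.0)
Conditions: Bu4NF, AcOH, THF, 0 °C
Reagents that add atoms: none
Why: Fluoride desilylation of an aryl silyl ether whose phenoxide leaving group is further activated by the ortho acyl group; acetic acid buffering keeps the acidic ArCH2C(=O)Ar position from enolate side reactions.

**Compound list**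

1 | 4-methoxybenzaldehyde | COc1ccc(C=O)cc1 | starting material
2 | 3-bromoprop-1-yne (propargyl bromide) | BrCC#C | starting material
3 | allenylzinc bromide (propa-1,2-dien-1-ylzinc bromide; not isolated) | C=C=C[Zn]Br | intermediate
4 | 1-(4-methoxyphenyl)but-3-yn-1-ol (racemic) | COc1ccc(C(O)CC#C)cc1 | intermediate
5 | tert-butyl{[1-(4-methoxyphenyl)but-3-yn-1-yl]oxy}dimethylsilane (racemic) | COc1ccc(C(CC#C)O[Si](C)(C)C(C)(C)C)cc1 | intermediate
6 | trichloroacetyl chloride | ClC(=O)C(Cl)(Cl)Cl | starting material
7 | dichloroketene (not isolated) | ClC(Cl)=C=O | intermediate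
8 | 3-{2-[tert-butyl(dimethyl)silyl]oxy-2-(4-methoxyphenyl)ethyl}-4,4-dichlorocyclobut-2-en-1-one (racemic) | COc1ccc(C(CC2=CC(=O)C2(Cl)Cl)O[Si](C)(C)C(C)(C)C)cc1 | intermediate
9 | 3-{2-[tert-butyl(dimethyl)silyl]oxy-2-(4-methoxyphenyl)ethyl}cyclobut-2-en-1-one (racemic) | COc1ccc(C(CC2=CC(=O)C2)O[Si](C)(C)C(C)(C)C)cc1 | intermediate
10 | ethyl 5-methylhexanoate | CCOC(=O)CCCC(C)C | starting material
11 | dibromomethane | BrCBr | starting material
12 | dibromomethyllithium (not isolated) | [Li]C(Br)Br | intermediate
13 | lithium 6-methylhept-1-yn-1-olate (ynolate; not isolated) | [Li+].[O-]C#CCCCC(C)C | intermediate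
14 | triisopropyl[(6-methylhept-1-yn-1-yl)oxy]silane | CC(C)CCCC#CO[Si](C(C)C)(C(C)C)C(C)C | intermediate
15 | 3-{2-[tert-butyl(dimethyl)silyl]oxy-2-(4-methoxyphenyl)ethyl}buta-1,3-dien-1-one (vinylketene; not isolated) | O=C=CC(=C)CC(O[Si](C)(C)C(C)(C)C)c1ccc(OC)cc1 | intermediate
16 | 4-{4-[tert-butyl(dimethyl)silyl]oxy-4-(4-methoxyphenyl)but-1-en-2-yl}-2-(4-methylpentyl)-3-(triisopropylsilyloxy)cyclobut-2-en-1-one (diastereomer mixture; not isolated) | O=C1C(CCCC(C)C)=C(O[Si](C(C)C)(C(C)C)C(C)C)C1C(=C)CC(O[Si](C)(C)C(C)(C)C)c1ccc(OC)cc1 | intermediate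
17 | 5-{2-[tert-butyl(dimethyl)silyl]oxy-2-(4-methoxyphenyl)ethyl}-2-(4-methylpentyl)-3-(triisopropylsilyloxy)hexa-1,3,5-trien-1-one, ketene carbon and vinyl group cis on the C3=C4 bond (not isolated) | O=C=C(CCCC(C)C)/C(O[Si](C(C)C)(C(C)C)C(C)C)=C\C(=C)CC(O[Si](C)(C)C(C)(C)C)c1ccc(OC)cc1 | intermediate
18 | 5-{2-[tert-butyl(dimethyl)silyl]oxy-2-(4-methoxyphenyl)ethyl}-2-(4-methylpentyl)-3-(triisopropylsilyloxy)cyclohexa-2,4-dien-1-one (not isolated) | O=C1CC(CC(O[Si](C)(C)C(C)(C)C)c2ccc(OC)cc2)=CC(O[Si](C(C)C)(C(C)C)C(C)C)=C1CCCC(C)C | intermediate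
19 | 5-{2-[tert-butyl(dimethyl)silyl]oxy-2-(4-methoxyphenyl)ethyl}-2-(4-methylpentyl)-3-(triisopropylsilyloxy)phenol (racemic) | COc1ccc(C(Cc2cc(O)c(CCCC(C)C)c(O[Si](C(C)C)(C(C)C)C(C)C)c2)O[Si](C)(C)C(C)(C)C)cc1 | intermediate
20 | 3-{2-[tert-butyl(dimethyl)silyl]oxy-2-(4-methoxyphenyl)ethyl}-6-(4-methylpentylidene)-5-(triisopropylsilyloxy)cyclohexa-2,4-dien-1-one (ortho-quinone methide; not isolated) | O=C1C=C(CC(O[Si](C)(C)C(C)(C)C)c2ccc(OC)cc2)C=C(O[Si](C(C)C)(C(C)C)C(C)C)C1=CCCC(C)C | intermediate
21 | 5-{2-[tert-butyl(dimethyl)silyl]oxy-2-(4-methoxyphenyl)ethyl}-2-(1-hydroxy-4-methylpentyl)-3-(triisopropylsilyloxy)phenol (diastereomer mixture; not isolated) | COc1ccc(C(Cc2cc(O)c(C(O)CCC(C)C)c(O[Si](C(C)C)(C(C)C)C(C)C)c2)O[Si](C)(C)C(C)(C)C)cc1 | intermediate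
22 | 1-[4-{2-[tert-butyl(dimethyl)silyl]oxy-2-(4-methoxyphenyl)ethyl}-2-hydroxy-6-(triisopropylsilyloxy)phenyl]-4-methylpentan-1-one (not isolated) | COc1ccc(C(Cc2cc(O)c(C(=O)CCC(C)C)c(O[Si](C(C)C)(C(C)C)C(C)C)c2)O[Si](C)(C)C(C)(C)C)cc1 | intermediate
23 | 1-{2-hydroxy-4-[2-(4-methoxyphenyl)-2-oxoethyl]-6-(triisopropylsilyloxy)phenyl}-4-methylpentan-1-one | COc1ccc(C(=O)Cc2cc(O)c(C(=O)CCC(C)C)c(O[Si](C(C)C)(C(C)C)C(C)C)c2)cc1 | intermediate
24 | 1-{2,6-dihydroxy-4-[2-(4-methoxyphenyl)-2-oxoethyl]phenyl}-4-methylpentan-1-one | COc1ccc(C(=O)Cc2cc(O)c(C(=O)CCC(C)C)c(O)c2)cc1 | target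

**Step count**

Total: 8 steps. Longest linear sequence: 7 steps (1 to 24 through steps 1, 2, 3, 4, 6, 7, 8); alkyne 14 is made in one parallel step (step 5).

**Steps most likely to fail**

Step 7. The quinone methide may tautomerise to the alkenylphenol, dimerise or cyclise before water adds, and the silyloxocarbenium ion may lose a proton and be oxidised further, so oxygen is not delivered cleanly to the chain carbon. The fallback sets out from cyclobutenone 9 and returns at 23; it brings the chain oxygen in with the alkyne. 4-Methylpentanal and ethynylmagnesium bromide (THF, 0 °C) should give 6-methylhept-1-yn-3-ol F1, which TBSCl and imidazole convert into tert-butyldimethyl[(6-methylhept-1-yn-3-yl)oxy]silane F2. Deprotonation with n-BuLi, oxygen transfer from lithium tert-butyl peroxide (from t-BuOOH and LiN(SiMe3)2) and O-silylation with TIPSOTf in one flask should give 3-(tert-butyldimethylsilyloxy)-6-methyl-1-(triisopropylsilyloxy)hept-1-yne F3. Annulation of F3 with 9 under the conditions of step 6 should give 5-{2-[tert-butyl(dimethyl)silyl]oxy-2-(4-methoxyphenyl)ethyl}-2-{1-[tert-butyl(dimethyl)silyl]oxy-4-methylpentyl}-3-(triisopropylsilyloxy)phenol F4, in which both benzylic carbons already carry oxygen. DDQ in CH2Cl2/pH 7 buffer should then turn both electron-rich benzylic silyl ethers into ketones by hydride abstraction and loss of silanol, which is 23.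

Step 6. The siloxyalkyne may be lost by hydrolysis or by silyl transfer to the phenolic product faster than the vinylketene captures it, and the vinylketene is then diverted into acylation of the product phenol. The fallback sets out from cyclobutenone 9 and returns at target 24; it uses an alkyl ynol ether, which has no transferable silyl group, and removes the alkyl group at the end. Ethoxyethyne, deprotonated with n-BuLi and alkylated with 1-iodo-4-methylpentane (THF/DMPU), should give 1-ethoxy-6-methylhept-1-yne F5. Heating F5 with 9 in toluene at 80 °C should give 5-{2-[tert-butyl(dimethyl)silyl]oxy-2-(4-methoxyphenyl)ethyl}-3-ethoxy-2-(4-methylpentyl)phenol F6 by the same cascade. DDQ in wet dioxane as in step 7 should give 1-{2-ethoxy-6-hydroxy-4-[2-(4-methoxyphenyl)-2-oxoethyl]phenyl}-4-methylpentan-1-one F7. BCl3 (CH2Cl2, −78 to 0 °C) should then cleave the ethyl ether that chelates to the adjacent ketone and leave the ring A methyl ether, which gives 24.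

Step 3. ZnCl2 or the acid chloride may ionise or acylate the 4-methoxybenzylic silyl ether, and dichloroketene may oligomerise before the unactivated alkyne traps it. The fallback sets out from alkyne 5 and returns at cyclobutenone 9; it is a zinc-free keteniminium–alkyne [2+2] cycloaddition that makes step 4 unnecessary. N,N-Dimethylacetamide, Tf2O and 2,4,6-collidine in ClCH2CH2Cl should give N,N-dimethylketeniminium triflate F8, which should add to 5 at reflux with the same regiochemistry to give 3-{2-[tert-butyl(dimethyl)silyl]oxy-2-(4-methoxyphenyl)ethyl}-N,N-dimethylcyclobut-2-en-1-iminium triflate F9. Hydrolysis with aqueous NaHCO3 should give 9 directly.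

**Further compounds**

F1 | step 7 | 6-methylhept-1-yn-3-ol | CC(C)CCC(O)C#C
F2 | step 7 | tert-butyldimethyl[(6-methylhept-1-yn-3-yl)oxy]silane | CC(C)CCC(C#C)O[Si](C)(C)C(C)(C)C
F3 | step 7 | 3-(tert-butyldimethylsilyloxy)-6-methyl-1-(triisopropylsilyloxy)hept-1-yne | CC(C)CCC(C#CO[Si](C(C)C)(C(C)C)C(C)C)O[Si](C)(C)C(C)(C)C
F4 | step 7 | 5-{2-[tert-butyl(dimethyl)silyl]oxy-2-(4-methoxyphenyl)ethyl}-2-{1-[tert-butyl(dimethyl)silyl]oxy-4-methylpentyl}-3-(triisopropylsilyloxy)phenol | COc1ccc(C(Cc2cc(O)c(C(CCC(C)C)O[Si](C)(C)C(C)(C)C)c(O[Si](C(C)C)(C(C)C)C(C)C)c2)O[Si](C)(C)C(C)(C)C)cc1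
F5 | step 6 | 1-ethoxy-6-methylhept-1-yne | CCOC#CCCCC(C)C
F6 | step 6 | 5-{2-[tert-butyl(dimethyl)silyl]oxy-2-(4-methoxyphenyl)ethyl}-3-ethoxy-2-(4-methylpentyl)phenol | CCOc1cc(CC(O[Si](C)(C)C(C)(C)C)c2ccc(OC)cc2)cc(O)c1CCCC(C)C
F7 | step 6 | 1-{2-ethoxy-6-hydroxy-4-[2-(4-methoxyphenyl)-2-oxoethyl]phenyl}-4-methylpentan-1-one | CCOc1cc(CC(=O)c2ccc(OC)cc2)cc(O)c1C(=O)CCC(C)C
F8 | step 3 | N,N-dimethylketeniminium triflate | C=C=[N+](C)C.[O-]S(=O)(=O)C(F)(F)F
F9 | step 3 | 3-{2-[tert-butyl(dimethyl)silyl]oxy-2-(4-methoxyphenyl)ethyl}-N,N-dimethylcyclobut-2-en-1-iminium triflate | COc1ccc(C(CC2=CC(=[N+](C)C)C2)O[Si](C)(C)C(C)(C)C)cc1.[O-]S(=O)(=O)C(F)(F)F
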